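Readings and results were computed for substances that don't exist, and the scatter is random.

Start from one ratio: bound single product over free single product. These are the flasks you take over, and this is what is asked of them.

the same everywhere: substrate 10 mM

| run | reagent | remark | time |
|---|---|---|---|
| Tuesday's | 18 mM | run made earlier |  |
| Saturday's | 30 mM | run made earlier |  |
| blue | 15.0 mM |  | 20 min |
| ochre | 20.0 mM |  | 20 min |
| green | 25.0 mM |  | 20 min |

| run | time / min | isomer of the product / % | substrate / % | double product / % | single product / % |
|---|---|---|---|---|---|
| Tuesday's | 1.33 | 0.3 | 73.4 | 0.7 | 18.7 |
| Tuesday's | 4.00 | 1.8 | 48.6 | 4.8 | 33.6 |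
| Tuesday's | 6.00 | 3.7 | 38.9 | 9.4 | 37.4 |
| Tuesday's | 10.0 | 8.1 | 27.5 | 18.4 | 37.3 |
| Tuesday's | 15.0 | 10.8 | 19.6 | 27.2 | 35.5 |
| Saturday's | 1.33 | 0.9 | 62.9 | 2.1 | 25.7 |
| Saturday's | 4.00 | 3.4 | 33.6 | 13.4 | 39.8 |
| Saturday's | 6.00 | 4.6 | 23.1 | 22.9 | 40.1 |
| Saturday's | 10.0 | 9.4 | 13.9 | 38.9 | 32.0 |
| Saturday's | 15.0 | 10.5 | 8.2 | 52.5 | 24.1 |

(standard deviation of a reading: 0.5 percentage points)

- the numbers in the tables scatter with a standard deviation of 0.5 percentage points
- a reading or a percentage of single product counts all its forms, free or not
- a reading of substrate is of its free form alone

- which of these there is most of at the end, counted by the substrate in it, blue (substrate / double product / single product / isomer of the product)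
- which of these there is most of at the end, counted by the substrate in it, ochre (substrate / double product / single product / isomer of the product)
- which of these there is most of at the end, counted by the substrate in it, green (substrate / double product / single product / isomer of the product)
- the largest of these amounts at the end, in percent of the substrate charged, blue
- the largest of these amounts at the end, in percent of the substrate charged, ochre
- the largest of these amounts at the end, in percent of the substrate charged, green

Add up Tuesday's reading at 4.00 min and 11.2 % of the substrate is missing; by 15.0 min the gap is 6.90 %. Substrate reads free and single product reads every form, so take the gap as idle adduct, one substrate held on one single product, in a fast pre-equilibrium. Bound over free is then K[substrate]. The gap, divided by [substrate] and [free single product], gives 0.103 mM⁻¹ on Tuesday's run and 0.0972 mM⁻¹ on Saturday's at 4.00 min. Carry 0.100 mM⁻¹ as the parking constant K, [idle adduct]/([substrate][free single product]), a reading with the scatter in it. The free share of single product is 1/(1+K[substrate]).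

At the last readings that share is 83.6 % on Tuesday's run and 92.4 % on Saturday's. Add no substrate to any flask: each mM added to free substrate raises the ratio by 0.100 mM⁻¹, and on this reckoning bound single product is out of reach of reagent.

The forecast expects single product at 35.5 % in blue, double product at 38.5 % in ochre and double product at 50.5 % in green, from “Interpolating double at about 2.4% per mM”. My reckoning gives no such amounts, but it tests that line: the reagent charges of the two runs differ by a factor of 1.67, the free shares by 1.11, so reagent moves the making of double product more than the free share does.

At 20 min blue holds most single product, at 34.3 %; ochre double product, at 39.4 %; green double product, at 51.4 %.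

    substrate + reagent → single product (k = 0.160 M⁻¹ s⁻¹)
    reagent + single product → double product (k = 0.120 M⁻¹ s⁻¹)
    reagent + double product → tris adduct (k = 0.00650 M⁻¹ s⁻¹)
    substrate + single product ⇌ idle adduct, settled at all times (K = 100 M⁻¹)
    single product ⇌ isomer of the product (K = 0.600, k = 7.90 × 10⁻⁴ s⁻¹)

Ochre ends with idle adduct at 6.80 %, counted as two, beside substrate at 12.9 %; 0.100 mM⁻¹ on that substrate gives a free share of 88.6 %, and the flask shows 88.6 %. The same flask as ochre with 17 mM of substrate ends with 19.7 % of it; 0.100 mM⁻¹ gives a free share of 74.9 %, the flask shows 74.9 %, and single product stands at 35.3 % over double product at 23.7 %.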